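Chain numbering: C1 = benzylic CH2, C2 = acetoxy-bearing CH, C13 = CH2OH. Retrosynthetic cuts, in order: the two O–benzyl bonds (phenol O and O13), the C6–C7 bond, the C7=C8 double bond of an octenyl precursor (this gives the carboxyl group on C6), the acetyl–O bond at C2, and the aryl–C1 bond.
Enabling feature: C6 and C7 are two alike, unactivated CH2 groups inside the unbranched C3–C12 methylene run, four C–C bonds from the C2 stereocentre and six from C13. No neighbour can polarise either carbon, but each can carry a carboxyl group that leaves as CO2, and a radical at either site has no β-leaving group and no π bond within easy reach.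
Key event: both halves are built as carboxylic acids (C6–CO2H and C7–CO2H), activated in the flask as N-hydroxyphthalimide esters and joined by nickel-electrocatalytic double decarboxylation at the cathode. The easily oxidised 3,5-dioxygenated benzene ring rules out the anodic (Kolbe) version.
Forward order: aryl ring + C1–C8 epoxide → C2 acetate → C6-bound acid; C7–C13 acid from 8-bromooctanoic acid; C6–C7 union; double hydrogenolysis.
Stereochemistry: C2 (R) comes from hydrolytic kinetic resolution of the terminal epoxide, and the C2–O bond is never broken afterwards.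

Key step: step 7

Remark: the given SMILES is read as 2R (O > CH2Ar > C3 > H); compounds 1, 3 and 10 are taken as catalogue chemicals.

Step 1
Reactants: 1 3-bromo-5-methoxyphenol
Product: 2 1-(benzyloxy)-3-bromo-5-methoxybenzene
Conditions: BnBr, K2CO3, DMF, rt
Reagents that add atoms: benzyl bromide, BrCc1ccccc1
Why: A Williamson ether synthesis on the phenoxide masks the acidic OH before Grignard formation with a group that leaves by hydrogenolysis at the end.

Step 2
Reactants: 3 rac-2-(hex-5-en-1-yl)oxirane (1,2-epoxy-7-octene)
Product: 4 (2R)-2-(hex-5-en-1-yl)oxirane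
Conditions: (R,R)-(salen)Co(III)OAc (0.5 mol %), H2O (0.55 equiv), neat, 0 °C → rt; distillation
Reagents that add atoms: none
Why: In the Jacobsen hydrolytic kinetic resolution the (R,R)-cobalt–salen catalyst hydrates the S-epoxide much faster, so the unreacted R-epoxide should be recovered in high enantiomeric purity and carries the future C2 stereocentre, while the remote alkene is inert.

Step 3
Reactants: 2 1-(benzyloxy)-3-bromo-5-methoxybenzene; 4 (2R)-2-(hex-5-en-1-yl)oxirane
Product: 7 (2R)-1-[3-(benzyloxy)-5-methoxyphenyl]oct-7-en-2-yl acetate, via aryl Grignard reagent 5 (not isolated), via magnesium alkoxide 6 (not isolated)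
Conditions: 2 (1.3 equiv), Mg, I2 (cat.), THF, reflux; then CuI (10 mol %), 4, THF, −30 → 0 °C; then Ac2O, DMAP (cat.), 0 °C → rt; 1 M HCl work-up
Reagents that add atoms: acetic anhydride, CC(=O)OC(C)=O; magnesium, [Mg] (stands only in 5 and 6)
Why: The copper-catalysed SN2 opening of a terminal epoxide by an aryl Grignard reagent takes place at the unsubstituted carbon, so the C2–O bond and its R configuration stay untouched, and the magnesium alkoxide is then O-acylated in the same flask by nucleophilic acyl substitution.

Step 4
Reactants: 7 (2R)-1-[3-(benzyloxy)-5-methoxyphenyl]oct-7-en-2-yl acetate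
Product: 8 (2R)-1-[3-(benzyloxy)-5-methoxyphenyl]-7-oxoheptan-2-yl acetate
Conditions: OsO4 (2 mol %), NaIO4 (4 equiv), 2,6-lutidine (2 equiv), dioxane/H2O 3:1, rt
Reagents that add atoms: sodium periodate, [Na+].[O-]I(=O)(=O)=O (terminal oxidant, source of the aldehyde oxygen by way of OsO4)
Why: The Lemieux–Johnson oxidation (catalytic dihydroxylation and periodate glycol cleavage, buffered with lutidine) removes C8, because the monosubstituted alkene is the only site open to osmylation and the acetate, ethers and arene are inert.

Step 5
Reactants: 8 (2R)-1-[3-(benzyloxy)-5-methoxyphenyl]-7-oxoheptan-2-yl acetate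
Product: 9 (6R)-6-acetoxy-7-[3-(benzyloxy)-5-methoxyphenyl]heptanoic acid
Conditions: NaClO2, 35 % H2O2, NaH2PO4, MeCN/H2O, 0–10 °C
Reagents that add atoms: sodium chlorite, [Na+].[O-]Cl=O
Why: The Pinnick–Lindgren chlorite oxidation at about pH 4 turns the aldehyde into the acid without touching the acetate, and hydrogen peroxide as scavenger should destroy hypochlorous acid before it can chlorinate the activated ring.

Step 6
Reactants: 10 8-bromooctanoic acid
Product: 11 8-(benzyloxy)octanoic acid
Conditions: BnOH (1.5 equiv), NaH (3 equiv), n-Bu4NI (cat.), THF, 0 °C → reflux; 1 M HCl work-up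
Reagents that add atoms: benzyl alcohol, OCc1ccccc1
Why: In this Williamson ether synthesis sodium benzyloxide displaces the primary bromide of the sodium carboxylate by SN2, and the carboxylate is too poor a nucleophile to compete.

Step 7
Reactants: 9 (6R)-6-acetoxy-7-[3-(benzyloxy)-5-methoxyphenyl]heptanoic acid; 11 8-(benzyloxy)octanoic acid
Product: 14 (2R)-13-(benzyloxy)-1-[3-(benzyloxy)-5-methoxyphenyl]tridecan-2-yl acetate, via head phthalimidyl ester 12 (not isolated), via tail phthalimidyl ester 13 (not isolated)
Conditions: (a) 9 (1 equiv), 11 (3 equiv), N-hydroxyphthalimide (4 equiv), DIC (4 equiv), CH2Cl2, rt, then evaporation; (b) NiCl2·6H2O (20 mol %), 2,2′:6′,2″-terpyridine (20 mol %), NaI, DMF, Zn(+)|Ni foam(−), undivided cell, constant current, rt; 1 M HCl work-up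
Reagents that add atoms: N-hydroxyphthalimide, O=C1c2ccccc2C(=O)N1O (its atoms stand only in 12 and 13 and leave again; none remain in 14)
Why: Cathodically formed low-valent (terpyridine)nickel passes one electron to the phthalimide unit of each ester, N–O cleavage and loss of CO2 give the primary radicals at C6 (from 12) and C7 (from 13), nickel takes them up one after the other, and reductive elimination from the dialkylnickel(III) species forms C6–C7 while the zinc anode supplies the two electrons. The closest known reaction type is the nickel-electrocatalytic doubly decarboxylative C(sp3)–C(sp3) cross-coupling of two N-hydroxyphthalimide esters made in situ, which is established for pairs of primary acids, is the reductive counterpart of the mixed Kolbe electrolysis and joins two carbons of like polarity. The reductive mode is chosen because an anodic coupling would oxidise the 3,5-dialkoxyphenyl ring before the carboxylates. No ring is closed and no stereocentre is formed; C2 lies four C–C bonds from the C6 radical, so β-scission or a 1,2-acyloxy shift is impossible and 1,5-hydrogen transfer from C2–H should be far slower than capture by nickel, which leaves the R configuration intact. The selectivity needed is cross- over homo-coupling of two nearly identical primary radicals; the substrates cannot bias it electronically, so it is secured by a threefold excess of the cheap acid 11, which on statistical grounds should send most radicals from 12 into 14, and by the stepwise polarity difference (none, one or two acetoxy–aryl head groups) that should make 14 easy to separate from both symmetrical dimers. Acetate, methyl ether and both benzyl ethers are inert at the mild potential at which the phthalimide esters are reduced.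

Step 8
Reactants: 14 (2R)-13-(benzyloxy)-1-[3-(benzyloxy)-5-methoxyphenyl]tridecan-2-yl acetate
Product: 15 (2R)-13-hydroxy-1-(3-hydroxy-5-methoxyphenyl)tridecan-2-yl acetate
Conditions: H2 (1 atm), 10 % Pd/C, EtOAc/EtOH, rt
Reagents that add atoms: none
Why: Catalytic hydrogenolysis cleaves both benzylic C–O bonds, whereas the C2 acetate is homobenzylic and is not hydrogenolysed, and the neutral medium excludes acetate hydrolysis or migration.

Compound list
1 | 3-bromo-5-methoxyphenol | COc1cc(O)cc(Br)c1 | starting material
2 | 1-(benzyloxy)-3-bromo-5-methoxybenzene | COc1cc(Br)cc(OCc2ccccc2)c1 | intermediate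
3 | rac-2-(hex-5-en-1-yl)oxirane (1,2-epoxy-7-octene) | C=CCCCCC1CO1 | starting material
4 | (2R)-2-(hex-5-en-1-yl)oxirane | C=CCCCC[C@@H]1CO1 | intermediate
5 | [3-(benzyloxy)-5-methoxyphenyl]magnesium bromide | COc1cc(OCc2ccccc2)cc([Mg]Br)c1 | intermediate
6 | bromomagnesium (2R)-1-[3-(benzyloxy)-5-methoxyphenyl]oct-7-en-2-olate | COc1cc(OCc2ccccc2)cc(C[C@@H](CCCCC=C)O[Mg]Br)c1 | intermediate
7 | (2R)-1-[3-(benzyloxy)-5-methoxyphenyl]oct-7-en-2-yl acetate | COc1cc(OCc2ccccc2)cc(C[C@@H](CCCCC=C)OC(C)=O)c1 | intermediate
8 | (2R)-1-[3-(benzyloxy)-5-methoxyphenyl]-7-oxoheptan-2-yl acetate | COc1cc(OCc2ccccc2)cc(C[C@@H](CCCCC=O)OC(C)=O)c1 | intermediate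
9 | (6R)-6-acetoxy-7-[3-(benzyloxy)-5-methoxyphenyl]heptanoic acid | COc1cc(OCc2ccccc2)cc(C[C@@H](CCCCC(=O)O)OC(C)=O)c1 | intermediate
10 | 8-bromooctanoic acid | OC(=O)CCCCCCCBr | starting material
11 | 8-(benzyloxy)octanoic acid | OC(=O)CCCCCCCOCc1ccccc1 | intermediate
12 | 1,3-dioxoisoindolin-2-yl (6R)-6-acetoxy-7-[3-(benzyloxy)-5-methoxyphenyl]heptanoate | COc1cc(OCc2ccccc2)cc(C[C@@H](CCCCC(=O)ON2C(=O)c3ccccc3C2=O)OC(C)=O)c1 | intermediate
13 | 1,3-dioxoisoindolin-2-yl 8-(benzyloxy)octanoate | O=C(CCCCCCCOCc1ccccc1)ON1C(=O)c2ccccc2C1=O | intermediate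
14 | (2R)-13-(benzyloxy)-1-[3-(benzyloxy)-5-methoxyphenyl]tridecan-2-yl acetate | COc1cc(OCc2ccccc2)cc(C[C@@H](CCCCCCCCCCCOCc2ccccc2)OC(C)=O)c1 | intermediate
15 | (2R)-13-hydroxy-1-(3-hydroxy-5-methoxyphenyl)tridecan-2-yl acetate | COc1cc(O)cc(C[C@@H](CCCCCCCCCCCO)OC(C)=O)c1 | target

Total step count: 8. Longest linear sequence: 6 (steps 1, 3, 4, 5, 7, 8; the line through step 2 is equally long).

Steps most likely to fail

Step 7.
- What may go wrong: statistical homocoupling of each radical, loss of radicals by hydrogen abstraction from the solvent, and fouling of the cathode.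
- The fallback replaces the second radical with a polar organometallic partner, so that cross-selectivity is built in. It sets out from 9 and comes back to the route at 14.
- Acid 9 is turned into 12 as before (N-hydroxyphthalimide, DIC, CH2Cl2), but 12 is now isolated by chromatography.
- Bought 7-bromoheptan-1-ol F1 is benzylated under acid catalysis (benzyl 2,2,2-trichloroacetimidate, TfOH cat., CH2Cl2) to benzyl 7-bromoheptyl ether F2. Magnesium insertion in THF gives [7-(benzyloxy)heptyl]magnesium bromide F3, and ZnCl2 (0.5 equiv) converts it into bis[7-(benzyloxy)heptyl]zinc F4.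
- A nickel-catalysed decarboxylative alkyl–alkyl Negishi coupling of 12 with F4 (NiCl2·glyme, 4,4′-di-tert-butyl-2,2′-bipyridine, THF/DMF, rt) forms the same C6–C7 bond and should give 14.

Step 3.
- What may go wrong: sluggish magnesium insertion into the electron-rich aryl bromide, competing opening of the epoxide by bromide, and incomplete acylation of the magnesium alkoxide.
- The fallback avoids any preformed organometallic reagent. It sets out from 2 and 4 and comes back at 7.
- A nickel-catalysed reductive cross-electrophile coupling of the aryl bromide with the epoxide is run under iodide co-catalysis (NiCl2·glyme, 2,2′-bipyridine, NaI, Et3N·HCl, Zn, DMPU, rt).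
- Iodide opens 4 at the terminal carbon to (2R)-1-iodooct-7-en-2-ol F5 in the flask, and nickel joins its C1 radical to the aryl group. The C2–O bond is again untouched, and (2R)-1-[3-(benzyloxy)-5-methoxyphenyl]oct-7-en-2-ol F6 results.
- Separate acetylation (Ac2O, pyridine, DMAP) leads to 7.

Step 5.
- What may go wrong: electrophilic chlorination of the doubly activated ring by hypochlorous acid or chlorine dioxide set free during the chlorite oxidation.
- The fallback brings the carboxyl carbon in at the acid oxidation level, so that the arene never meets an oxidant. It sets out from 2 and comes back at 9, bypassing steps 2–5.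
- Bought ethyl hept-6-enoate F7 is epoxidised (mCPBA, CH2Cl2) to rac-ethyl 5-(oxiran-2-yl)pentanoate F8. This is resolved with (R,R)-(salen)Co(III)OAc and water to ethyl 5-[(2R)-oxiran-2-yl]pentanoate F9.
- Grignard reagent 5, made from 2 as in step 3, opens F9 under CuI catalysis at −40 °C, where the ester should not compete, to give ethyl (6R)-7-[3-(benzyloxy)-5-methoxyphenyl]-6-hydroxyheptanoate F10.
- Saponification (LiOH, THF/H2O) gives (6R)-7-[3-(benzyloxy)-5-methoxyphenyl]-6-hydroxyheptanoic acid F11. Acetylation (Ac2O, pyridine, then aqueous hydrolysis of the mixed anhydride) gives 9.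

Further compounds
F1 | step 7 | 7-bromoheptan-1-ol (bought) | OCCCCCCCBr
F2 | step 7 | benzyl 7-bromoheptyl ether | BrCCCCCCCOCc1ccccc1
F3 | step 7 | [7-(benzyloxy)heptyl]magnesium bromide | Br[Mg]CCCCCCCOCc1ccccc1
F4 | step 7 | bis[7-(benzyloxy)heptyl]zinc | C(CCCCCCOCc1ccccc1)[Zn]CCCCCCCOCc1ccccc1
F5 | step 3 | (2R)-1-iodooct-7-en-2-ol | C=CCCCC[C@@H](O)CI
F6 | step 3 | (2R)-1-[3-(benzyloxy)-5-methoxyphenyl]oct-7-en-2-ol | COc1cc(OCc2ccccc2)cc(C[C@@H](CCCCC=C)O)c1
F7 | step 5 | ethyl hept-6-enoate (bought) | C=CCCCCC(=O)OCC
F8 | step 5 | rac-ethyl 5-(oxiran-2-yl)pentanoate | CCOC(=O)CCCCC1CO1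
F9 | step 5 | ethyl 5-[(2R)-oxiran-2-yl]pentanoate | CCOC(=O)CCCC[C@@H]1CO1
F10 | step 5 | ethyl (6R)-7-[3-(benzyloxy)-5-methoxyphenyl]-6-hydroxyheptanoate | COc1cc(OCc2ccccc2)cc(C[C@@H](CCCCC(=O)OCC)O)c1
F11 | step 5 | (6R)-7-[3-(benzyloxy)-5-methoxyphenyl]-6-hydroxyheptanoic acid | COc1cc(OCc2ccccc2)cc(C[C@@H](CCCCC(=O)O)O)c1
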